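## Analysis of the target

7-O-Methyltetrahydroochnaflavone is an unsymmetrical biflavanone. Two 2-aryl-2,3-dihydro-4H-chromen-4-one units are joined by a diaryl ether between C3' of ring B of the first unit and C4''' of the para-substituted phenyl ring of the second. The first unit carries 5-OH and 7-OMe on ring A and 4'-OH on ring B; the second is a 5'',7''-dihydroxy unit. The only stereocentres are C2 and C2'', both S and both benzylic ether carbons. They lie nine bonds apart, so neither can direct the other and each must be set by a reagent or catalyst.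

Flavanones are fragile toward base: enolization at C3 expels the ring A phenoxide (E1cB) to a 2'-hydroxychalcone, and re-closure scrambles C2. Strong acid can ionize the benzylic C2–O1 bond, and the free phloroglucinol-type ring is easily oxidized. The synthesis is hard because the two resorcinol-type benzo rings are almost identical yet only O7 is methylated, because both remote stereocentres must survive every later step, and because the diaryl ether is non-symmetric.

The plan rests on ring A'' (C4a''–C5''–C6''–C7''–C8''–C8a''). With C4'' it is an acylphloroglucinol, a cyclized polyketide whose oxygens at C5'', C7'' and C8a'' mark former chain carbonyls. It can therefore be made last, from an open chain, by forming C4a''–C5''.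

## Retrosynthetic reasoning

**22 from 21.** The last step only cuts two O–benzyl bonds, at O4' and O5. Benzyl ethers survive base, acid and 110 °C and are removed under neutral conditions that do not open a flavanone, so the sensitive tetraphenol appears only at the end.

**21 from 19 through 20.** The C4a''–C5'' bond is cut and ring A'' is unravelled to the dihydropyranone 19, whose C6 carries a masked acetoacetyl chain as a dioxinone. This is the one disconnection that makes the carbocycle from a chain. Ring A'' then needs no protecting groups and its oxygen pattern follows from the chain. The forward step must generate the acylketene 20, acylate pyranone C5 with it and aromatize, all without touching C2'', C2 or the finished first flavanone. A ketene acylates any hydroxyl it meets, so 19 is designed without one: O5 is benzylated like O4'.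

**19 from 18 and 6.** The C2–C1' bond is cut. Two reasons fix this choice.
- A flavanone cannot be present during strongly basic chain building, because its enolate opens to the chalcone and racemizes.
- Making the first benzo ring by a second dioxinone cyclization would leave two indistinguishable 7-hydroxyls and a second unprecedented step.

The first flavanone is therefore attached last among the C–C bond formations. It is made by a neutral, catalytic, enantioselective conjugate addition of the arylboronic acid 18 to the chromone 6, which already holds the 7-methyl ether and the protected O5. The forward reaction must set C2 by catalyst control and leave the dioxinone and the dihydropyranone alone.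

**18 from 17 from 16.** The C–B bond is traced back to a C–Br bond. The bromide is inert to base, acid and hydrogenation, so it is carried from the start and converted to boron just before use.

**16 from 14 through 15.** The pyranone O1''–C8a'' bond is cut (cyclodehydration of a δ-hydroxy-β-diketone). The C2''–O bond is never broken, so the configuration of 14 is carried into the ring.

**14 from 13 and 2; 2 from 1.** The bond between the amide carbonyl carbon of 13 and the terminal carbon of 2 is cut (Claisen-type acylation of a dianion). This brings in all six remaining carbons of ring A'' at once. It is the only strongly basic step on the main line and it precedes any flavanone. Compound 2 comes from 1 by acetylation at the methyl group.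

**13 from 12 from 11 from 10.** The stereocentre C2'' is traced to the ketone of 10 and set by asymmetric hydrogenation. The sense of this reaction is secure and the bromide and benzyl ether tolerate it. The ester is then converted to the amide that acylates cleanly.

**10 from 9 from 7 and 8.** The ester carbon is added to the methyl ketone of 9. The diaryl ether C–O bond is cut to phenol 7 and fluoride 8. The acetyl group of 8 activates the fluoride and afterwards becomes C2''–C3''.

**6 from 4 through 5; 4 from 3.** The pyranone of 6 is formed by adding one carbon to the acetyl group of 4. Compound 4 is 3 with one of its two equivalent hydroxyls benzylated.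

## Alternatives that were turned down

**Alternative 1:** Both pyranone rings are opened at C3=C4 and C3''=C4''. The bis(diene) A1 has two branched aryl allyl ethers, each ortho to an α-silyloxyvinyl group. A ruthenium alkylidene would close both pairs by enol ether ring-closing metathesis to the bis(4-silyloxy-2H-chromene) A2. Desilylation, peri-demethylation at O5 and debenzylation would follow.
- For: enol ether metathesis is established, so on precedent this key step is stronger than step 14. Both heterocycles close in one neutral operation. Both benzo rings are bought with their oxygen pattern, so O7 is differentiated from the outset.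
- Against: in A1 each stereocentre is a benzylic and allylic aryl ether of a 2,6-disubstituted electron-rich phenol. Such C–O bonds ionize easily and can undergo [3,3] shift to the free ortho position. Ruthenium hydrides can isomerize the allyl ether and erase the centre. The closure is also slow, since it forms a trisubstituted enol ether next to a peri substituent. A2 still needs three further operations, one of them a selective demethylation.
- Comparison: the chosen route sets C2'' and C2 by catalytic reactions of predictable sense and never makes them allylic. In exchange for weaker precedent it builds ring A'' without any protecting group on it.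

**Alternative 2:** Ring C of the first unit is opened at O1–C2 and C3–C4. The aldehyde A3 and an orthoformate would give a 4-methoxy ortho-quinone methide under a confined chiral Brønsted acid. This would add across the vinyl group of the styrene A4 to give the cis-4-methoxyflavan A5, whose bromide is the handle for the second unit.
- For: very convergent. The pyran ring and C2 arise in one catalytic step from simple parts, and the 7-methyl ether is bought. In speed of reaching the first flavanone skeleton it is stronger than the chosen route.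
- Against: C4 is at the wrong oxidation level. Converting the 4-methoxy group to the ketone passes through a 4-flavanyl cation on a phloroglucinol ring, which eliminates or oligomerizes. A stereocentre at C4 is made only to be destroyed. The electron-rich styrene A4 can polymerize under strong acid. Enantiocontrol with so oxygenated an aldehyde as A3 is unproven. The second flavanone remains unsolved.
- Comparison: step 13 delivers the first flavanone at the correct oxidation level in one step, and step 14 addresses the second.

**Alternative 3:** Both pyranone rings are opened at O1–C2 and O1''–C2'' to the bis(chalcone epoxide) A6. Acid would free the ortho phenols, which attack the benzylic epoxide carbons with inversion to give the bis-trans-dihydroflavonol A7. Both C3 hydroxyls must then be removed.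
- For: chalcone formation and asymmetric chalcone epoxidation are reliable, the closure is stereospecific in principle, and both halves are handled alike. On precedent and symmetry it is stronger.
- Against: the benzylic epoxide carbons carry para-oxygenated aryl groups and would open with carbocation character, eroding the stereochemical relay. 5-Exo attack to benzofuranones competes. The two relay hydroxyls need a reductive removal next to a ketone, where the C2–O1 bond can also be expelled. Every phenol needs protection, and the two chalcone halves still need differentiating.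
- Comparison: the chosen route creates no stereocentre or oxygen that must be removed again and needs protection at only two oxygens.

Key step: step 14

Assumption: compounds 3, 7 and 8 are taken as catalogue chemicals; 7 is otherwise available from 5-bromosalicylaldehyde by O-benzylation and Dakin-type oxidation.

## Route

Step 1
Reactants: 1 2,2,6-trimethyl-4H-1,3-dioxin-4-one
Product: 2 2,2-dimethyl-6-(2-oxopropyl)-4H-1,3-dioxin-4-one
Conditions: LiN(SiMe3)2 (2 equiv), 1 (2 equiv), THF, −78 °C; AcCl (1 equiv); aq. NH4Cl
Reagents that add atoms: acetyl chloride, CC(=O)Cl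
Why: Deprotonation at the 6-methyl group gives the lithium dienolate, which is C-acylated at its terminal carbon (vinylogous Claisen condensation); the more acidic product quenches a second equivalent of dienolate, hence the excess.

Step 2
Reactants: 3 1-(2,6-dihydroxy-4-methoxyphenyl)ethan-1-one
Product: 4 1-[2-(benzyloxy)-6-hydroxy-4-methoxyphenyl]ethan-1-one
Conditions: BnBr (1.05 equiv), K2CO3, acetone, reflux
Reagents that add atoms: benzyl bromide, BrCc1ccccc1
Why: Williamson etherification of one of two equivalent phenols; the remaining hydroxyl is locked in a hydrogen bond to the carbonyl and should react far more slowly, so mono-alkylation is expected.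

Step 3
Reactants: 4 1-[2-(benzyloxy)-6-hydroxy-4-methoxyphenyl]ethan-1-one
Product: 6 5-(benzyloxy)-7-methoxy-4H-chromen-4-one, via enaminone 5 (not isolated)
Conditions: Me2NCH(OMe)2, toluene, 95 °C; then aq. HCl (2 M), CH2Cl2, 40 °C
Reagents that add atoms: N,N-dimethylformamide dimethyl acetal, COC(OC)N(C)C
Why: Condensation of the methyl ketone with the amide acetal gives the enaminone; acid then promotes conjugate addition of the free phenol and loss of dimethylamine (enaminone route to chromones).

Step 4
Reactants: 7 2-(benzyloxy)-5-bromophenol; 8 1-(4-fluorophenyl)ethan-1-one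
Product: 9 1-{4-[2-(benzyloxy)-5-bromophenoxy]phenyl}ethan-1-one
Conditions: K2CO3, DMF, 120 °C
Reagents that add atoms: none
Why: Nucleophilic aromatic substitution of the fluoride activated by the para acetyl group; the bromide of 7 is meta to the phenoxide and not activated, so it is retained.

Step 5
Reactants: 9 1-{4-[2-(benzyloxy)-5-bromophenoxy]phenyl}ethan-1-one
Product: 10 ethyl 3-{4-[2-(benzyloxy)-5-bromophenoxy]phenyl}-3-oxopropanoate
Conditions: NaH (2.5 equiv), (EtO)2CO (3 equiv), THF, reflux; aq. HCl
Reagents that add atoms: diethyl carbonate, CCOC(=O)OCC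
Why: Crossed Claisen condensation of the ketone enolate with the carbonate; formation of the stabilized β-keto ester enolate drives it to completion.

Step 6
Reactants: 10 ethyl 3-{4-[2-(benzyloxy)-5-bromophenoxy]phenyl}-3-oxopropanoate
Product: 11 ethyl (3S)-3-{4-[2-(benzyloxy)-5-bromophenoxy]phenyl}-3-hydroxypropanoate
Conditions: [RuCl(p-cymene)((R)-BINAP)]Cl (1 mol%), H2 (30 bar), EtOH, 60 °C
Reagents that add atoms: none
Why: Noyori asymmetric hydrogenation: the β-keto ester chelates divalent ruthenium and hydride reaches the ketone face selected by (R)-BINAP, the sense that gives (R)-3-hydroxybutanoates; because aryl outranks CH2CO2Et the same spatial outcome is named S, the configuration needed at C2''. Aryl bromide and benzyl ether are inert to this homogeneous catalyst.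

Step 7
Reactants: 11 ethyl (3S)-3-{4-[2-(benzyloxy)-5-bromophenoxy]phenyl}-3-hydroxypropanoate
Product: 12 (3S)-3-{4-[2-(benzyloxy)-5-bromophenoxy]phenyl}-3-hydroxy-N-methoxy-N-methylpropanamide
Conditions: MeNH(OMe)·HCl (3 equiv), i-PrMgCl (6 equiv), THF, −20 to 0 °C
Reagents that add atoms: N,O-dimethylhydroxylamine hydrochloride, CNOC.Cl
Why: Aminolysis of the ester by the magnesium amide to the Weinreb amide; the hydroxyl is a magnesium alkoxide during the reaction, which prevents β-elimination, and the stereocentre is not involved.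

Step 8
Reactants: 12 (3S)-3-{4-[2-(benzyloxy)-5-bromophenoxy]phenyl}-3-hydroxy-N-methoxy-N-methylpropanamide
Product: 13 (3S)-3-{4-[2-(benzyloxy)-5-bromophenoxy]phenyl}-N-methoxy-N-methyl-3-[(triethylsilyl)oxy]propanamide
Conditions: Et3SiCl, imidazole, DMF, 0 to 23 °C
Reagents that add atoms: chlorotriethylsilane, CC[Si](Cl)(CC)CC
Why: Silylation of the secondary alcohol; the triethylsilyl ether survives the dianion step and is removed later by mild acid.

Step 9
Reactants: 13 (3S)-3-{4-[2-(benzyloxy)-5-bromophenoxy]phenyl}-N-methoxy-N-methyl-3-[(triethylsilyl)oxy]propanamide; 2 2,2-dimethyl-6-(2-oxopropyl)-4H-1,3-dioxin-4-one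
Product: 14 6-[(6S)-6-{4-[2-(benzyloxy)-5-bromophenoxy]phenyl}-2,4-dioxo-6-[(triethylsilyl)oxy]hexyl]-2,2-dimethyl-4H-1,3-dioxin-4-one
Conditions: 2 (2.2 equiv), LiN(i-Pr)2 (4.3 equiv), THF, −78 °C; then 13, −78 to −40 °C; aq. NH4Cl
Reagents that add atoms: none
Why: Double deprotonation of 2 gives a dianion that reacts at its terminal carbon with the Weinreb amide (Claisen-type acylation); the chelated tetrahedral intermediate prevents over-addition, and the amide base is kept just below two equivalents per 2 so that no free amide base meets the aryl bromide.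

Step 10
Reactants: 14 6-[(6S)-6-{4-[2-(benzyloxy)-5-bromophenoxy]phenyl}-2,4-dioxo-6-[(triethylsilyl)oxy]hexyl]-2,2-dimethyl-4H-1,3-dioxin-4-one
Product: 16 6-{[(2S)-2-{4-[2-(benzyloxy)-5-bromophenoxy]phenyl}-4-oxo-3,4-dihydro-2H-pyran-6-yl]methyl}-2,2-dimethyl-4H-1,3-dioxin-4-one, via hydroxy diketone 15 (not isolated)
Conditions: aq. HF (48%), MeCN, 0 °C; extraction; TsOH·H2O (10 mol%), CH2Cl2, 4 Å MS, 23 °C
Reagents that add atoms: none
Why: Desilylation frees the δ-hydroxyl, which adds to the C2 carbonyl of the hexyl chain (6-exo-trig hemiketal); acid-catalysed dehydration gives the conjugated 2,3-dihydro-4H-pyran-4-one. The carbinol C–O bond is not broken, so S is retained.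

Step 11
Reactants: 16 6-{[(2S)-2-{4-[2-(benzyloxy)-5-bromophenoxy]phenyl}-4-oxo-3,4-dihydro-2H-pyran-6-yl]methyl}-2,2-dimethyl-4H-1,3-dioxin-4-one
Product: 17 6-{[(2S)-2-{4-[2-(benzyloxy)-5-(4,4,5,5-tetramethyl-1,3,2-dioxaborolan-2-yl)phenoxy]phenyl}-4-oxo-3,4-dihydro-2H-pyran-6-yl]methyl}-2,2-dimethyl-4H-1,3-dioxin-4-one
Conditions: B2pin2 (1.2 equiv), Pd2(dba)3 (1 mol%), XPhos (4 mol%), potassium 2-ethylhexanoate (2.5 equiv), i-PrOAc, 35 °C
Reagents that add atoms: bis(pinacolato)diboron, CC1(C)OB(OC1(C)C)B1OC(C)(C)C(C)(C)O1
Why: Miyaura borylation (oxidative addition of zerovalent palladium into the C–Br bond, carboxylate-assisted transmetalation with the diboron, reductive elimination); the lipophilic carboxylate lets it run at 35 °C, well below the temperature at which the dioxinone fragments, and the base is too weak to deprotonate the substrate.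

Step 12
Reactants: 17 6-{[(2S)-2-{4-[2-(benzyloxy)-5-(4,4,5,5-tetramethyl-1,3,2-dioxaborolan-2-yl)phenoxy]phenyl}-4-oxo-3,4-dihydro-2H-pyran-6-yl]methyl}-2,2-dimethyl-4H-1,3-dioxin-4-one
Product: 18 [4-(benzyloxy)-3-(4-{(2S)-6-[(2,2-dimethyl-4-oxo-4H-1,3-dioxin-6-yl)methyl]-4-oxo-3,4-dihydro-2H-pyran-2-yl}phenoxy)phenyl]boronic acid
Conditions: NaIO4 (3 equiv), THF/H2O (4:1), 23 °C; then aq. HCl (1 M)
Reagents that add atoms: water, O
Why: The boronate hydrolysis equilibrium is pulled to the boronic acid because periodate cleaves the liberated pinacol (glycol cleavage); the substrate has no glycol, sulfide or free phenol for periodate to attack.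

Step 13
Reactants: 18 [4-(benzyloxy)-3-(4-{(2S)-6-[(2,2-dimethyl-4-oxo-4H-1,3-dioxin-6-yl)methyl]-4-oxo-3,4-dihydro-2H-pyran-2-yl}phenoxy)phenyl]boronic acid; 6 5-(benzyloxy)-7-methoxy-4H-chromen-4-one
Product: 19 (2S)-5-(benzyloxy)-2-[4-(benzyloxy)-3-(4-{(2S)-6-[(2,2-dimethyl-4-oxo-4H-1,3-dioxin-6-yl)methyl]-4-oxo-3,4-dihydro-2H-pyran-2-yl}phenoxy)phenyl]-7-methoxy-2,3-dihydro-4H-chromen-4-one
Conditions: [Rh(OH)(L)]2 (3 mol%), L = (S)-(6,6'-dimethoxybiphenyl-2,2'-diyl)bis[bis(3,4,5-trifluorophenyl)phosphine], 6 (2 equiv), CH2Cl2/H2O (10:1), 25 °C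
Reagents that add atoms: none
Why: Hayashi–Miyaura asymmetric 1,4-addition: 18 transmetalates to the monovalent rhodium hydroxide, the chromone C2=C3 bond inserts into the aryl–rhodium bond and water releases the flavanone without base. The (S)-biaryl bisphosphine selects the chromone face by the same model as (S)-BINAP with cyclic enones, which corresponds to 2S; the remote C2'' has no say. The β-carbons of the dihydropyranone and dioxinone are fully substituted and oxygen-bearing and should not insert.

Step 14
Reactants: 19 (2S)-5-(benzyloxy)-2-[4-(benzyloxy)-3-(4-{(2S)-6-[(2,2-dimethyl-4-oxo-4H-1,3-dioxin-6-yl)methyl]-4-oxo-3,4-dihydro-2H-pyran-2-yl}phenoxy)phenyl]-7-methoxy-2,3-dihydro-4H-chromen-4-one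
Product: 21 (2S)-5-(benzyloxy)-2-[4-(benzyloxy)-3-{4-[(2S)-5,7-dihydroxy-4-oxo-3,4-dihydro-2H-chromen-2-yl]phenoxy}phenyl]-7-methoxy-2,3-dihydro-4H-chromen-4-one, via acylketene 20 (not isolated)
Conditions: toluene (0.002 M), 4 Å MS, argon, 110 °C
Reagents that add atoms: none
Why: Proposed new method: at 110 °C the dioxinone of 19 loses acetone by retro-hetero-Diels–Alder reaction to give acylketene 20. Pyranone C5, the nucleophilic α-carbon of a vinylogous ester, attacks the ketene carbon in a 6-(enolendo)-exo-dig C-acylation that forms C4a''–C5'' and closes ring A''; the same bond can form by thermal 6π-electrocyclization of the dienylketene that results when the C8'' methylene enolizes. The cyclohexadienone so formed tautomerizes to the 5'',7''-dihydroxy arene, which makes the sequence irreversible. The closest known reaction types are thermal dioxinone-to-acylketene C-acylations, the Claisen-type cyclization of 3,5,7-triketo esters to acylphloroglucinols and the dienylketene electrocyclization of benzannulations. No stereocentre is formed, and with neither acid nor base present neither pyranone ring can open, so C2 and C2'' are carried through. The step needs C-acylation at C5 to beat ketene dimerization and hydration, which high dilution and dry solvent favour. Compound 19 has no free hydroxyl to trap the ketene, and aldol-type foldings are excluded because the C8a'' carbonyl is locked as the ring enol ether.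

Step 15
Reactants: 21 (2S)-5-(benzyloxy)-2-[4-(benzyloxy)-3-{4-[(2S)-5,7-dihydroxy-4-oxo-3,4-dihydro-2H-chromen-2-yl]phenoxy}phenyl]-7-methoxy-2,3-dihydro-4H-chromen-4-one
Product: 22 7-O-methyltetrahydroochnaflavone, (2S)-5-hydroxy-2-[4-hydroxy-3-{4-[(2S)-5,7-dihydroxy-4-oxo-3,4-dihydro-2H-chromen-2-yl]phenoxy}phenyl]-7-methoxy-2,3-dihydro-4H-chromen-4-one
Conditions: H2 (1 atm), Pd/C (10 wt%), EtOAc/THF, 23 °C
Reagents that add atoms: none
Why: Hydrogenolysis of the two aryl benzyl ethers under neutral conditions; the reaction is stopped at full debenzylation so that the slower cleavage of the cyclic benzylic C2–O1 bonds does not set in.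

## Compound list

1 | 2,2,6-trimethyl-4H-1,3-dioxin-4-one | CC1=CC(=O)OC(C)(C)O1 | starting material
2 | 2,2-dimethyl-6-(2-oxopropyl)-4H-1,3-dioxin-4-one | CC(=O)CC1=CC(=O)OC(C)(C)O1 | intermediate
3 | 1-(2,6-dihydroxy-4-methoxyphenyl)ethan-1-one | COc1cc(O)c(C(C)=O)c(O)c1 | starting material
4 | 1-[2-(benzyloxy)-6-hydroxy-4-methoxyphenyl]ethan-1-one | COc1cc(O)c(C(C)=O)c(OCc2ccccc2)c1 | intermediate
5 | (E)-1-[2-(benzyloxy)-6-hydroxy-4-methoxyphenyl]-3-(dimethylamino)prop-2-en-1-one | COc1cc(O)c(C(=O)/C=C/N(C)C)c(OCc2ccccc2)c1 | intermediate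
6 | 5-(benzyloxy)-7-methoxy-4H-chromen-4-one | COc1cc(OCc2ccccc2)c2c(c1)OC=CC2=O | intermediate
7 | 2-(benzyloxy)-5-bromophenol | Oc1cc(Br)ccc1OCc1ccccc1 | starting material
8 | 1-(4-fluorophenyl)ethan-1-one | CC(=O)c1ccc(F)cc1 | starting material
9 | 1-{4-[2-(benzyloxy)-5-bromophenoxy]phenyl}ethan-1-one | CC(=O)c1ccc(Oc2cc(Br)ccc2OCc2ccccc2)cc1 | intermediate
10 | ethyl 3-{4-[2-(benzyloxy)-5-bromophenoxy]phenyl}-3-oxopropanoate | CCOC(=O)CC(=O)c1ccc(Oc2cc(Br)ccc2OCc2ccccc2)cc1 | intermediate
11 | ethyl (3S)-3-{4-[2-(benzyloxy)-5-bromophenoxy]phenyl}-3-hydroxypropanoate | CCOC(=O)C[C@H](O)c1ccc(Oc2cc(Br)ccc2OCc2ccccc2)cc1 | intermediate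
12 | (3S)-3-{4-[2-(benzyloxy)-5-bromophenoxy]phenyl}-3-hydroxy-N-methoxy-N-methylpropanamide | CON(C)C(=O)C[C@H](O)c1ccc(Oc2cc(Br)ccc2OCc2ccccc2)cc1 | intermediate
13 | (3S)-3-{4-[2-(benzyloxy)-5-bromophenoxy]phenyl}-N-methoxy-N-methyl-3-[(triethylsilyl)oxy]propanamide | CON(C)C(=O)C[C@H](O[Si](CC)(CC)CC)c1ccc(Oc2cc(Br)ccc2OCc2ccccc2)cc1 | intermediate
14 | 6-[(6S)-6-{4-[2-(benzyloxy)-5-bromophenoxy]phenyl}-2,4-dioxo-6-[(triethylsilyl)oxy]hexyl]-2,2-dimethyl-4H-1,3-dioxin-4-one | CC1(C)OC(=O)C=C(CC(=O)CC(=O)C[C@H](O[Si](CC)(CC)CC)c2ccc(Oc3cc(Br)ccc3OCc3ccccc3)cc2)O1 | intermediate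
15 | 6-[(6S)-6-{4-[2-(benzyloxy)-5-bromophenoxy]phenyl}-6-hydroxy-2,4-dioxohexyl]-2,2-dimethyl-4H-1,3-dioxin-4-one (in equilibrium with its cyclic hemiketal) | CC1(C)OC(=O)C=C(CC(=O)CC(=O)C[C@H](O)c2ccc(Oc3cc(Br)ccc3OCc3ccccc3)cc2)O1 | intermediate
16 | 6-{[(2S)-2-{4-[2-(benzyloxy)-5-bromophenoxy]phenyl}-4-oxo-3,4-dihydro-2H-pyran-6-yl]methyl}-2,2-dimethyl-4H-1,3-dioxin-4-one | CC1(C)OC(=O)C=C(CC2=CC(=O)C[C@@H](c3ccc(Oc4cc(Br)ccc4OCc4ccccc4)cc3)O2)O1 | intermediate
17 | 6-{[(2S)-2-{4-[2-(benzyloxy)-5-(4,4,5,5-tetramethyl-1,3,2-dioxaborolan-2-yl)phenoxy]phenyl}-4-oxo-3,4-dihydro-2H-pyran-6-yl]methyl}-2,2-dimethyl-4H-1,3-dioxin-4-one | CC1(C)OC(=O)C=C(CC2=CC(=O)C[C@@H](c3ccc(Oc4cc(B5OC(C)(C)C(C)(C)O5)ccc4OCc4ccccc4)cc3)O2)O1 | intermediate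
18 | [4-(benzyloxy)-3-(4-{(2S)-6-[(2,2-dimethyl-4-oxo-4H-1,3-dioxin-6-yl)methyl]-4-oxo-3,4-dihydro-2H-pyran-2-yl}phenoxy)phenyl]boronic acid | CC1(C)OC(=O)C=C(CC2=CC(=O)C[C@@H](c3ccc(Oc4cc(B(O)O)ccc4OCc4ccccc4)cc3)O2)O1 | intermediate
19 | (2S)-5-(benzyloxy)-2-[4-(benzyloxy)-3-(4-{(2S)-6-[(2,2-dimethyl-4-oxo-4H-1,3-dioxin-6-yl)methyl]-4-oxo-3,4-dihydro-2H-pyran-2-yl}phenoxy)phenyl]-7-methoxy-2,3-dihydro-4H-chromen-4-one (cyclization precursor) | COc1cc(OCc6ccccc6)c2c(c1)O[C@H](c1ccc(OCc3ccccc3)c(Oc3ccc([C@@H]4CC(=O)C=C(CC5=CC(=O)OC(C)(C)O5)O4)cc3)c1)CC2=O | intermediate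
20 | acylketene from 19: 4-[(2S)-2-aryl-4-oxo-3,4-dihydro-2H-pyran-6-yl]-3-oxobut-1-en-1-one, aryl as in 19 | COc1cc(OCc6ccccc6)c2c(c1)O[C@H](c1ccc(OCc3ccccc3)c(Oc3ccc([C@@H]4CC(=O)C=C(CC(=O)C=C=O)O4)cc3)c1)CC2=O | intermediate
21 | (2S)-5-(benzyloxy)-2-[4-(benzyloxy)-3-{4-[(2S)-5,7-dihydroxy-4-oxo-3,4-dihydro-2H-chromen-2-yl]phenoxy}phenyl]-7-methoxy-2,3-dihydro-4H-chromen-4-one (4',5-di-O-benzyl target) | COc1cc(OCc6ccccc6)c2c(c1)O[C@H](c1ccc(OCc3ccccc3)c(Oc3ccc([C@@H]4CC(=O)c5c(O)cc(O)cc5O4)cc3)c1)CC2=O | intermediate
22 | 7-O-methyltetrahydroochnaflavone | COc1cc(O)c2c(c1)O[C@H](c1ccc(O)c(Oc3ccc([C@@H]4CC(=O)c5c(O)cc(O)cc5O4)cc3)c1)CC2=O | target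

## Step count and least certain steps

Total step count: 15. Longest linear sequence: 12 (steps 4 to 15); step 1 and steps 2 to 3 are side branches.

Because C2'' and C2 are set by two independent catalysts, a minor enantiomer from either step ends up in a diastereomer of 19, which should be separable.

**Step 14 (key step).** The most likely failure is that the ketene is consumed by intermolecular dimerization or by hydration and decarboxylation before the weakly nucleophilic push-pull carbon C5 reaches it. Thermolysis of 16, which lacks the first flavanone, is a cheap early test.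

Fallback by known chemistry: the second flavanone is made the way the first is, by conjugate addition to a ready-made ring A'' chromone. The fallback sets out from 7 and returns at 22.
- Chan–Lam etherification of 7 with 4-chlorophenylboronic acid (Cu(OAc)2, pyridine, 4 Å MS, CH2Cl2, air) would give 1-(benzyloxy)-4-bromo-2-(4-chlorophenoxy)benzene F1.
- Bromide-selective Miyaura borylation (PdCl2(dppf), B2pin2, KOAc, dioxane, 80 °C) would give the pinacol boronate F2, and periodate cleavage as in step 12 the boronic acid F3.
- 1,4-Addition to 6 under the conditions of step 13 would give the (2S)-flavanone chloride F4.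
- Borylation of the aryl chloride (Pd2(dba)3, XPhos, B2pin2, potassium 2-ethylhexanoate, 50 °C) would give the boronate F5, and periodate cleavage the boronic acid F6.
- A second 1,4-addition with the same catalyst to 5,7-bis(benzyloxy)-4H-chromen-4-one F7 (from commercial 5,7-dihydroxy-4H-chromen-4-one, BnBr, K2CO3, DMF) would give the tetra-O-benzyl biflavanone F8.
- Hydrogenolysis as in step 15 would give 22.

**Step 13.** Protodeboronation of the electron-rich boronic acid may outrun insertion of the electron-rich chromone, and the labile dioxinone limits how far the conditions can be forced. The facial sense rests on the enone model; if it were opposite, the antipodal ligand would be used.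

Fallback: the order of ring construction is changed so that the coupling partner no longer carries the dioxinone. It sets out from 16 and returns at 21.
- Thermolysis of 16 under the conditions of step 14 would give (2S)-2-{4-[2-(benzyloxy)-5-bromophenoxy]phenyl}-5,7-dihydroxy-2,3-dihydro-4H-chromen-4-one F9.
- Borylation as in step 11 with extra carboxylate would give the pinacol boronate F10.
- Transesterification with diethanolamine and dilute acid would give the boronic acid F11.
- 1,4-Addition of F11 to 6 with the catalyst of step 13 would give 21.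

**Step 11.** Oxidative addition into the electron-rich aryl bromide may be slow at 35 °C, and the higher temperature that would cure this starts the cycloreversion of the dioxinone; protodebromination may also compete.

Fallback: boron is introduced before the dioxinone exists. It sets out from 13 and returns at 17.
- Borylation of 13 under standard conditions (PdCl2(dppf), B2pin2, KOAc, dioxane, 80 °C) would give the boronate Weinreb amide F12.
- Acylation of the dianion of 2 as in step 9 would give the boronate diketo-dioxinone F13.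
- Fluoride-free desilylation and cyclodehydration (pyridinium tosylate, MeOH; then TsOH·H2O, CH2Cl2) would give 17.

**Step 9.** The dianion may act as a base instead of a nucleophile: enolization of the amide followed by β-elimination of silanolate, or incomplete acylation.

Fallback: the C–C bond is made by aldol addition and the oxidation level is adjusted afterwards. It sets out from 13 and returns at 14.
- Reduction of 13 with i-Bu2AlH (THF, −78 °C) would give (3S)-3-{4-[2-(benzyloxy)-5-bromophenoxy]phenyl}-3-[(triethylsilyl)oxy]propanal F14.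
- Addition of the dianion of 2 would give the 4-hydroxy-2-oxo adduct F15 as a mixture of C4 epimers.
- Oxidation with Dess–Martin periodinane would converge both epimers on 14.

**Step 15.** Over-reduction is the risk: hydrogenolytic opening of the benzylic C2–O1 and C2''–O1'' bonds once the benzyl ethers are gone.

Fallback: Lewis-acid debenzylation in place of hydrogenation. It sets out from 21 and returns at 22. BCl3 with pentamethylbenzene as cation scavenger (CH2Cl2, −78 °C) cleaves both benzyl ethers while the non-chelated 7-methyl ether should survive at that temperature. This fallback makes no new compound (F0).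

## Further compounds

F1 | step 14 | 1-(benzyloxy)-4-bromo-2-(4-chlorophenoxy)benzene | Clc1ccc(Oc2cc(Br)ccc2OCc2ccccc2)cc1
F2 | step 14 | 2-[4-(benzyloxy)-3-(4-chlorophenoxy)phenyl]-4,4,5,5-tetramethyl-1,3,2-dioxaborolane | CC1(C)OB(OC1(C)C)c1ccc(OCc2ccccc2)c(Oc2ccc(Cl)cc2)c1
F3 | step 14 | [4-(benzyloxy)-3-(4-chlorophenoxy)phenyl]boronic acid | OB(O)c1ccc(OCc2ccccc2)c(Oc2ccc(Cl)cc2)c1
F4 | step 14 | (2S)-5-(benzyloxy)-2-[4-(benzyloxy)-3-(4-chlorophenoxy)phenyl]-7-methoxy-2,3-dihydro-4H-chromen-4-one | COc1cc(OCc6ccccc6)c2c(c1)O[C@H](c1ccc(OCc3ccccc3)c(Oc3ccc(Cl)cc3)c1)CC2=O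
F5 | step 14 | (2S)-5-(benzyloxy)-2-{4-(benzyloxy)-3-[4-(4,4,5,5-tetramethyl-1,3,2-dioxaborolan-2-yl)phenoxy]phenyl}-7-methoxy-2,3-dihydro-4H-chromen-4-one | COc1cc(OCc6ccccc6)c2c(c1)O[C@H](c1ccc(OCc3ccccc3)c(Oc3ccc(B4OC(C)(C)C(C)(C)O4)cc3)c1)CC2=O
F6 | step 14 | [4-(2-(benzyloxy)-5-{(2S)-5-(benzyloxy)-7-methoxy-4-oxo-3,4-dihydro-2H-chromen-2-yl}phenoxy)phenyl]boronic acid | COc1cc(OCc6ccccc6)c2c(c1)O[C@H](c1ccc(OCc3ccccc3)c(Oc3ccc(B(O)O)cc3)c1)CC2=O
F7 | step 14 | 5,7-bis(benzyloxy)-4H-chromen-4-one | O=C1C=COc2cc(OCc3ccccc3)cc(OCc3ccccc3)c12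
F8 | step 14 | (2S)-5-(benzyloxy)-2-[4-(benzyloxy)-3-{4-[(2S)-5,7-bis(benzyloxy)-4-oxo-3,4-dihydro-2H-chromen-2-yl]phenoxy}phenyl]-7-methoxy-2,3-dihydro-4H-chromen-4-one | COc1cc(OCc6ccccc6)c2c(c1)O[C@H](c1ccc(OCc3ccccc3)c(Oc3ccc([C@@H]4CC(=O)c5c(OCc7ccccc7)cc(OCc7ccccc7)cc5O4)cc3)c1)CC2=O
F9 | step 13 | (2S)-2-{4-[2-(benzyloxy)-5-bromophenoxy]phenyl}-5,7-dihydroxy-2,3-dihydro-4H-chromen-4-one | O=C1C[C@@H](c2ccc(Oc3cc(Br)ccc3OCc3ccccc3)cc2)Oc2cc(O)cc(O)c12
F10 | step 13 | (2S)-2-{4-[2-(benzyloxy)-5-(4,4,5,5-tetramethyl-1,3,2-dioxaborolan-2-yl)phenoxy]phenyl}-5,7-dihydroxy-2,3-dihydro-4H-chromen-4-one | CC1(C)OB(OC1(C)C)c1ccc(OCc2ccccc2)c(Oc2ccc([C@@H]3CC(=O)c4c(O)cc(O)cc4O3)cc2)c1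
F11 | step 13 | [4-(benzyloxy)-3-{4-[(2S)-5,7-dihydroxy-4-oxo-3,4-dihydro-2H-chromen-2-yl]phenoxy}phenyl]boronic acid | OB(O)c1ccc(OCc2ccccc2)c(Oc2ccc([C@@H]3CC(=O)c4c(O)cc(O)cc4O3)cc2)c1
F12 | step 11 | (3S)-3-{4-[2-(benzyloxy)-5-(4,4,5,5-tetramethyl-1,3,2-dioxaborolan-2-yl)phenoxy]phenyl}-N-methoxy-N-methyl-3-[(triethylsilyl)oxy]propanamide | CON(C)C(=O)C[C@H](O[Si](CC)(CC)CC)c1ccc(Oc2cc(B3OC(C)(C)C(C)(C)O3)ccc2OCc2ccccc2)cc1
F13 | step 11 | 6-[(6S)-6-{4-[2-(benzyloxy)-5-(4,4,5,5-tetramethyl-1,3,2-dioxaborolan-2-yl)phenoxy]phenyl}-2,4-dioxo-6-[(triethylsilyl)oxy]hexyl]-2,2-dimethyl-4H-1,3-dioxin-4-one | CC1(C)OC(=O)C=C(CC(=O)CC(=O)C[C@H](O[Si](CC)(CC)CC)c2ccc(Oc3cc(B4OC(C)(C)C(C)(C)O4)ccc3OCc3ccccc3)cc2)O1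
F14 | step 9 | (3S)-3-{4-[2-(benzyloxy)-5-bromophenoxy]phenyl}-3-[(triethylsilyl)oxy]propanal | O=CC[C@H](O[Si](CC)(CC)CC)c1ccc(Oc2cc(Br)ccc2OCc2ccccc2)cc1
F15 | step 9 | 6-[(6S)-6-{4-[2-(benzyloxy)-5-bromophenoxy]phenyl}-4-hydroxy-2-oxo-6-[(triethylsilyl)oxy]hexyl]-2,2-dimethyl-4H-1,3-dioxin-4-one (C4 epimers) | CC1(C)OC(=O)C=C(CC(=O)CC(O)C[C@H](O[Si](CC)(CC)CC)c2ccc(Oc3cc(Br)ccc3OCc3ccccc3)cc2)O1
F0 | step 15 | none | none
A1 | alternative 1 | bis(diene): each ring A aryl ether of a (1S)-1-arylprop-2-en-1-ol with an ortho 1-(tert-butyldimethylsilyloxy)vinyl group | COc1cc(OC)c(C(=C)O[Si](C)(C)C(C)(C)C)c(c1)O[C@H](c2ccc(OCc3ccccc3)c(Oc3ccc([C@H](C=C)Oc4cc(OCc5ccccc5)cc(OCc5ccccc5)c4C(=C)O[Si](C)(C)C(C)(C)C)cc3)c2)C=C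
A2 | alternative 1 | bis(4-silyloxy-2H-chromene), the bis(silyl enol ether) of the protected biflavanone | COc1cc(OC)c2c(c1)O[C@H](c1ccc(OCc3ccccc3)c(Oc3ccc([C@@H]4C=C(O[Si](C)(C)C(C)(C)C)c5c(OCc6ccccc6)cc(OCc6ccccc6)cc5O4)cc3)c1)C=C2O[Si](C)(C)C(C)(C)C
A3 | alternative 2 | 2,6-dihydroxy-4-methoxybenzaldehyde | COc1cc(O)c(C=O)c(O)c1
A4 | alternative 2 | 1-(benzyloxy)-2-(4-bromophenoxy)-4-vinylbenzene | C=Cc1ccc(OCc2ccccc2)c(Oc2ccc(Br)cc2)c1
A5 | alternative 2 | (2S,4S)-2-[4-(benzyloxy)-3-(4-bromophenoxy)phenyl]-4,7-dimethoxychroman-5-ol (cis-4-methoxyflavan) | COc1cc(O)c2c(c1)O[C@H](c1ccc(OCc3ccccc3)c(Oc3ccc(Br)cc3)c1)C[C@@H]2OC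
A6 | alternative 3 | bis(trans-chalcone epoxide) with all phenols as methoxymethyl ethers | COCOc1cc(OC)cc(OCOC)c1C(=O)[C@@H]2O[C@H]2c2ccc(OCOC)c(Oc3ccc([C@@H]4O[C@H]4C(=O)c4c(OCOC)cc(OCOC)cc4OCOC)cc3)c2
A7 | alternative 3 | 3,3''-dihydroxy target (bis-trans-dihydroflavonol) | COc1cc(O)c2c(c1)O[C@H](c1ccc(O)c(Oc3ccc([C@@H]4[C@@H](O)C(=O)c5c(O)cc(O)cc5O4)cc3)c1)[C@@H](O)C2=O
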